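**Retrosynthetic overview**

- The target is a depside. Ring A is olivetolic acid, ring B is a 3-chloro-2-hydroxy-4-methoxy-6-pentylbenzoyl unit on the 4-oxygen of ring A. The last step frees the ring A acid from a benzyl ester by hydrogenolysis.
- Ring B is cut at C3–C4 and C1–C6 into two three-carbon pieces. One is a 4-chloro-1,3-bis(trimethylsilyloxy)diene already attached to the 4-oxygen of ring A (ester carbon, C1, C2, chlorinated C3). The other is 1,1-dimethoxyoct-1-en-3-one (C4 with OMe, C5, C6 with pentyl).
- The diene comes from an aryl 4-chloroacetoacetate, made by capture of chloroacetylketene (from 6-(chloromethyl)dioxinone) at the 4-OH of benzyl olivetolate. The enone acetal comes from hexanoyl chloride and 1,1-dichloroethene.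
- Order of rings: ring A is bought, the depside C–O bond is made second, and ring B is closed last on the acyl side of that ester.
- The strategy rests on the C2(OH)–C3(Cl)–C4(OMe) triad of ring B. A chlorine between two oxygens cannot be placed cleanly by chlorinating a finished resorcylate because C5 competes, so C3 arrives already chlorinated from the chloromethyl carbon of the acetoacetate.

Key step: step 8

Remark: the silyl enol ethers 8 to 10 and the transient adducts 16 and 17 are expected as mixtures of geometric isomers or stereoisomers and are drawn without configuration; all of these elements disappear when ring B becomes aromatic, and the target has no stereocentre.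

**Route**

Step 1
Reactants: 1 olivetolic acid (2,4-dihydroxy-6-pentylbenzoic acid)
Product: 2 benzyl 2,4-dihydroxy-6-pentylbenzoate
Conditions: BnBr (1.05 equiv), KHCO3 (1.1 equiv), DMF, 20 °C
Reagents that add atoms: benzyl bromide BrCc1ccccc1
Why: KHCO3 ionises only the carboxylic acid, and the carboxylate is benzylated by SN2 displacement of bromide (carboxylate O-alkylation) while the un-ionised phenols stay free and the mild temperature avoids decarboxylation of the β-resorcylic acid.

Step 2
Reactants: 3 2,2,6-trimethyl-4H-1,3-dioxin-4-one
Product: 5 6-(chloromethyl)-2,2-dimethyl-4H-1,3-dioxin-4-one, via lithium dienolate 4 (not isolated)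
Conditions: LiN(iPr)2 (1.1 equiv), THF, −78 °C; then cannulated into C2Cl6 (1.2 equiv), THF, −50 → −20 °C
Reagents that add atoms: hexachloroethane ClC(Cl)(Cl)C(Cl)(Cl)Cl
Why: Kinetic deprotonation of the 6-methyl group gives dienolate 4, which takes a chlorine at its γ-carbon from hexachloroethane acting as a positive-chlorine donor (electrophilic γ-halogenation of a vinylogous ester enolate), inverse addition keeping the product away from excess base.

Step 3
Reactants: 2 benzyl 2,4-dihydroxy-6-pentylbenzoate; 5 6-(chloromethyl)-2,2-dimethyl-4H-1,3-dioxin-4-one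
Product: 7 benzyl 4-[(4-chloro-3-oxobutanoyl)oxy]-2-hydroxy-6-pentylbenzoate, via chloroacetylketene 6 (not isolated)
Conditions: 5 (1.1 equiv), toluene, 110 °C, acetone distilled off
Reagents that add atoms: none
Why: At 110 °C the dioxinone undergoes retro-hetero-Diels–Alder cleavage to acetone and acylketene 6, which is trapped by the free para-hydroxyl of 2 (acylketene acylation of a phenol), the ortho-hydroxyl being deactivated by its hydrogen bond to the benzyl ester carbonyl.

Step 4
Reactants: 7 benzyl 4-[(4-chloro-3-oxobutanoyl)oxy]-2-hydroxy-6-pentylbenzoate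
Product: 8 benzyl 4-{[4-chloro-3-(trimethylsilyloxy)but-2-enoyl]oxy}-6-pentyl-2-(trimethylsilyloxy)benzoate
Conditions: Me3SiCl (3 equiv), Et3N (3 equiv), toluene, 20 °C; filtered under argon, concentrated, used crude
Reagents that add atoms: chlorotrimethylsilane C[Si](C)(C)Cl
Why: Amine-mediated O-silylation converts the enol form of the β-keto ester into the conjugated 3-silyloxy enoate and caps the remaining phenol as its silyl ether (silyl enol ether formation by soft enolisation), which removes both acidic protons before the strong base of the next step.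

Step 5
Reactants: 8 benzyl 4-{[4-chloro-3-(trimethylsilyloxy)but-2-enoyl]oxy}-6-pentyl-2-(trimethylsilyloxy)benzoate
Product: 10 benzyl 4-{[4-chloro-1,3-bis(trimethylsilyloxy)buta-1,3-dien-1-yl]oxy}-6-pentyl-2-(trimethylsilyloxy)benzoate, via lithium dienolate 9 (not isolated)
Conditions: Me3SiCl (1.5 equiv), then LiN(iPr)2 (1.1 equiv), THF, −78 → 0 °C; pentane, filtration under argon, used crude
Reagents that add atoms: chlorotrimethylsilane C[Si](C)(C)Cl
Why: LiN(iPr)2 removes the γ-proton next to chlorine of the 3-silyloxy enoate to give dienolate 9, which is silylated on oxygen by the Me3SiCl already present (ketene silyl acetal formation with in situ quench), the low temperature and immediate trapping suppressing loss of aryloxide to a ketene while the far less acidic benzylic positions stay untouched.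

Step 6
Reactants: 11 hexanoyl chloride; 12 1,1-dichloroethene
Product: 14 1,1-dichlorooct-1-en-3-one, via 1,1,1-trichlorooctan-3-one 13 (not isolated)
Conditions: AlCl3 (1.1 equiv), CH2Cl2, 0 → 20 °C; ice/aq HCl; distillation under reduced pressure (−HCl)
Reagents that add atoms: none
Why: The acylium ion from hexanoyl chloride and AlCl3 adds to the CH2 terminus of the alkene to give a chlorine-stabilised cation that collects chloride (Friedel–Crafts-type acylation of an alkene), and trichloro ketone 13 then loses HCl to the conjugated dichlorovinyl ketone.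

Step 7
Reactants: 14 1,1-dichlorooct-1-en-3-one
Product: 15 1,1-dimethoxyoct-1-en-3-one
Conditions: NaOMe (2.0 equiv), MeOH, 0 → 20 °C; distilled, stored cold under argon
Reagents that add atoms: sodium methoxide C[O-].[Na+]
Why: Methoxide replaces both vinylic chlorides by two successive conjugate addition–elimination events at the β-carbon of the enone (nucleophilic vinylic substitution), and exactly two equivalents at low temperature limit further addition of methanol to an ortho ester.

Step 8
Reactants: 10 benzyl 4-{[4-chloro-1,3-bis(trimethylsilyloxy)buta-1,3-dien-1-yl]oxy}-6-pentyl-2-(trimethylsilyloxy)benzoate; 15 1,1-dimethoxyoct-1-en-3-one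
Product: 18 benzyl 4-[(3-chloro-2-hydroxy-4-methoxy-6-pentylbenzoyl)oxy]-2-hydroxy-6-pentylbenzoate, via open-chain Michael adduct 16 (not isolated), via cyclic aldol adduct 17 (not isolated)
Conditions: 15 (1.5 equiv), TiCl4 (1.5 equiv), 4 Å molecular sieves, CH2Cl2, −78 → 20 °C; then 10% aq HCl
Reagents that add atoms: none
Why: TiCl4 binds the ketone oxygen of 15 and turns its dimethoxy carbon into a vinylogous oxocarbenium centre; the chlorine-bearing terminal carbon of diene 10 adds there in a Mukaiyama–Michael sense and methoxide is expelled, giving β-methoxy enone 16 (bond C3–C4 of ring B). The carbon of the surviving ketene silyl acetal then attacks the titanium-activated pentyl ketone in an intramolecular Mukaiyama aldol reaction to give 17 (bond C1–C6), and loss of water followed by enolisation makes ring B aromatic with ester, OH, Cl, OMe and pentyl all in place. The closest known reaction type is the TiCl4-mediated formal [3+3] cyclocondensation of 1,3-bis(silyloxy)buta-1,3-dienes, 4-chloro dienes included, with 3-oxo ketene acetals and 3-alkoxy enones, which gives 4-methoxysalicylates and 3-chlorosalicylates. Ring B is closed in a 6-(enolexo)-exo-trig mode; no stereocentre remains, since those of 16 and 17 are erased on aromatisation. The step needs regioselectivity, the terminal diene carbon going to the acetal carbon and not to the ketone; this is secured because that terminus is the most nucleophilic site of the diene and the Lewis-acid-activated dimethoxy carbon is the softer conjugate position, after which the central carbon can reach only the ketone. The aryl ester, the benzyl ester and the aryl silyl ether of ring A should tolerate TiCl4 at low temperature, and the silyl ether falls off in the acidic work-up.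

Step 9
Reactants: 18 benzyl 4-[(3-chloro-2-hydroxy-4-methoxy-6-pentylbenzoyl)oxy]-2-hydroxy-6-pentylbenzoate
Product: 19 4-[(3-chloro-2-hydroxy-4-methoxy-6-pentylbenzoyl)oxy]-2-hydroxy-6-pentylbenzoic acid (target CNP0310773.0)
Conditions: H2 (1 atm), 10% Pd/C, EtOAc, 20 °C, stopped after uptake of 1 equiv H2
Reagents that add atoms: none
Why: Palladium-catalysed hydrogenolysis of the benzylic C–O bond frees the carboxylic acid much faster than the electron-rich aryl chloride is reduced in neutral ethyl acetate, and the aryl ester, methyl ether and phenols are inert, so stopping at one equivalent of hydrogen should give the target.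

**Compound list**

1 | olivetolic acid (2,4-dihydroxy-6-pentylbenzoic acid) | CCCCCc1cc(O)cc(O)c1C(=O)O | starting material
2 | benzyl 2,4-dihydroxy-6-pentylbenzoate | CCCCCc1cc(O)cc(O)c1C(=O)OCc1ccccc1 | intermediate
3 | 2,2,6-trimethyl-4H-1,3-dioxin-4-one | CC1=CC(=O)OC(C)(C)O1 | starting material
4 | lithium 2,2-dimethyl-6-methylidene-6H-1,3-dioxin-4-olate (lithium dienolate of 3) | C=C1C=C(O[Li])OC(C)(C)O1 | intermediate
5 | 6-(chloromethyl)-2,2-dimethyl-4H-1,3-dioxin-4-one | CC1(C)OC(CCl)=CC(=O)O1 | intermediate
6 | chloroacetylketene (4-chlorobut-1-ene-1,3-dione) | O=C=CC(=O)CCl | intermediate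
7 | benzyl 4-[(4-chloro-3-oxobutanoyl)oxy]-2-hydroxy-6-pentylbenzoate | CCCCCc1cc(OC(=O)CC(=O)CCl)cc(O)c1C(=O)OCc1ccccc1 | intermediate
8 | benzyl 4-{[4-chloro-3-(trimethylsilyloxy)but-2-enoyl]oxy}-6-pentyl-2-(trimethylsilyloxy)benzoate (enol ether geometry not defined) | CCCCCc1cc(OC(=O)C=C(O[Si](C)(C)C)CCl)cc(O[Si](C)(C)C)c1C(=O)OCc1ccccc1 | intermediate
9 | lithium dienolate of 8 (O-lithio ketene acetal, geometry not defined) | CCCCCc1cc(OC(O[Li])=CC(O[Si](C)(C)C)=CCl)cc(O[Si](C)(C)C)c1C(=O)OCc1ccccc1 | intermediate
10 | benzyl 4-{[4-chloro-1,3-bis(trimethylsilyloxy)buta-1,3-dien-1-yl]oxy}-6-pentyl-2-(trimethylsilyloxy)benzoate (geometry not defined) | CCCCCc1cc(OC(O[Si](C)(C)C)=CC(O[Si](C)(C)C)=CCl)cc(O[Si](C)(C)C)c1C(=O)OCc1ccccc1 | intermediate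
11 | hexanoyl chloride | CCCCCC(=O)Cl | starting material
12 | 1,1-dichloroethene | C=C(Cl)Cl | starting material
13 | 1,1,1-trichlorooctan-3-one | CCCCCC(=O)CC(Cl)(Cl)Cl | intermediate
14 | 1,1-dichlorooct-1-en-3-one | CCCCCC(=O)C=C(Cl)Cl | intermediate
15 | 1,1-dimethoxyoct-1-en-3-one | CCCCCC(=O)C=C(OC)OC | intermediate
16 | benzyl 4-{[4-chloro-5-methoxy-3,7-dioxo-1-(trimethylsilyloxy)dodeca-1,5-dien-1-yl]oxy}-6-pentyl-2-(trimethylsilyloxy)benzoate (open-chain Michael adduct, drawn metal-free, racemic at C4, geometry not defined) | CCCCCC(=O)C=C(OC)C(Cl)C(=O)C=C(O[Si](C)(C)C)Oc1cc(CCCCC)c(C(=O)OCc2ccccc2)c(O[Si](C)(C)C)c1 | intermediate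
17 | benzyl 4-[(3-chloro-6-hydroxy-4-methoxy-2-oxo-6-pentylcyclohex-4-ene-1-carbonyl)oxy]-6-pentyl-2-(trimethylsilyloxy)benzoate (cyclic aldol adduct, drawn metal-free, mixture of stereoisomers) | CCCCCC1(O)C=C(OC)C(Cl)C(=O)C1C(=O)Oc1cc(CCCCC)c(C(=O)OCc2ccccc2)c(O[Si](C)(C)C)c1 | intermediate
18 | benzyl 4-[(3-chloro-2-hydroxy-4-methoxy-6-pentylbenzoyl)oxy]-2-hydroxy-6-pentylbenzoate | CCCCCc1cc(OC(=O)c2c(CCCCC)cc(OC)c(Cl)c2O)cc(O)c1C(=O)OCc1ccccc1 | intermediate
19 | 4-[(3-chloro-2-hydroxy-4-methoxy-6-pentylbenzoyl)oxy]-2-hydroxy-6-pentylbenzoic acid (CNP0310773.0) | CCCCCc1cc(OC(=O)c2c(CCCCC)cc(OC)c(Cl)c2O)cc(O)c1C(=O)O | target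

**Step count**

Total: 9 steps. Longest linear sequence: 6 steps (steps 1 or 2, then 3, 4, 5, 8, 9).

**Steps most likely to fail**

Step 8. The first carbon–carbon bond may form with the wrong regiochemistry (attack at the ketone), the diene may simply be desilylated back to the keto ester, or the aryl ester may be cleaved by loss of aryloxide under the Lewis acid. The fallback builds ring B before the depside bond and sets out from 15. Commercial methyl 4-chloro-3-oxobutanoate is silylated with Me3SiCl and Et3N to methyl 4-chloro-3-(trimethylsilyloxy)but-2-enoate F1, and then with LiN(iPr)2 and Me3SiCl at −78 °C to 4-chloro-1-methoxy-1,3-bis(trimethylsilyloxy)buta-1,3-diene F2. Cyclocondensation of F2 with 15 under TiCl4 in CH2Cl2 should give methyl 3-chloro-2-hydroxy-4-methoxy-6-pentylbenzoate F3. Saponification with KOH in aqueous DMSO and cold acidification should give 3-chloro-2-hydroxy-4-methoxy-6-pentylbenzoic acid F4. Coupling of F4 with 2 by trifluoroacetic anhydride in toluene at 20 °C (mixed-anhydride acylation of the more nucleophilic 4-OH) comes back to the route at 18.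

Step 5. The lithium dienolate of an aryl ester may expel the aryloxide to give a ketene before it is silylated, silylation may go to carbon, or the hindered aryl silyl ether of ring A may be incomplete and consume base. The fallback gives up the lithium enolate altogether: setting out from 7, threefold soft enolisation and silylation with Me3SiOTf (3.3 equiv) and Et3N (3.5 equiv) in Et2O at 0 °C should lead in one flask, without any anionic ester enolate, to 10, where it rejoins the route; it makes no compound outside the list (F0).

Step 3. The acylketene may dimerise or decompose faster than the weakly nucleophilic phenol captures it, the hydrogen-bonded 2-OH may be acylated as well, or the chloromethyl ketone may alkylate a phenol at 110 °C. The fallback replaces thermal cycloreversion by low-temperature acylation: diketene and chlorine in CH2Cl2 at −20 °C give 4-chloro-3-oxobutanoyl chloride F5, which is added to 2 and pyridine (1 equiv) in CH2Cl2 at −40 °C and returns to the route at 7.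

**Further compounds**

F1 | step 8 | methyl 4-chloro-3-(trimethylsilyloxy)but-2-enoate | COC(=O)C=C(O[Si](C)(C)C)CCl
F2 | step 8 | 4-chloro-1-methoxy-1,3-bis(trimethylsilyloxy)buta-1,3-diene | COC(O[Si](C)(C)C)=CC(O[Si](C)(C)C)=CCl
F3 | step 8 | methyl 3-chloro-2-hydroxy-4-methoxy-6-pentylbenzoate | CCCCCc1cc(OC)c(Cl)c(O)c1C(=O)OC
F4 | step 8 | 3-chloro-2-hydroxy-4-methoxy-6-pentylbenzoic acid | CCCCCc1cc(OC)c(Cl)c(O)c1C(=O)O
F0 | step 5 | none | none
F5 | step 3 | 4-chloro-3-oxobutanoyl chloride | O=C(Cl)CC(=O)CCl
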